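Readings and results were generated by integration with constants of no real substance; noise was put on by code.

The red run and its neighbours, amber and teal, have split two chemists, Ines and Marek.

| flask | starting material | reagent | time |
|---|---|---|---|
| red | 0.100 M | 0.300 M |  |
| amber | 0.0600 M | 0.260 M |  |
| teal | 0.100 M | 0.600 M |  |
| green | 0.100 M | 1.90 M | 110 s |

| run | time / s | [target] / M |
|---|---|---|
| red run | 14 | 0.0083 |
| red run | 28 | 0.0154 |
| red run | 41 | 0.0191 |
| red run | 55 | 0.0240 |
| red run | 69 | 0.0269 |
| red run | 82 | 0.0283 |
| red run | 96 | 0.0302 |
| red run | 110 | 0.0304 |
| amber run | 14 | 0.0070 |
| amber run | 28 | 0.0093 |
| amber run | 41 | 0.0127 |
| amber run | 55 | 0.0162 |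
| amber run | 69 | 0.0189 |
| amber run | 82 | 0.0179 |
| amber run | 96 | 0.0185 |
| amber run | 110 | 0.0181 |
| teal run | 14 | 0.0168 |
| teal run | 28 | 0.0248 |
| teal run | 41 | 0.0310 |
| teal run | 55 | 0.0316 |
| teal run | 69 | 0.0324 |
| teal run | 82 | 0.0321 |
| teal run | 96 | 0.0319 |
| teal run | 110 | 0.0302 |

(readings scatter by 8 × 10⁻⁴ M)

- how the opening rate goes with [starting material] round the charge of the red run: the exponent of the rate at two percent of starting material gone to target (one fixed amount of target, the same in the runs compared)
- how the opening rate goes with [reagent] round the charge of the red run: the exponent of the rate at two percent of starting material gone to target
- target in the green run at 110 s, as a share of the starting material charged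
- which of these the readings show (the substrate pairs with itself / the second partner is lost by itself / the product speeds the reaction / nothing beyond the main steps / the product decays)

- Overall: starting material + reagent -> target.
- Constant volume, constant temperature.
- Readings of a species count what is bound in complexes too.
- "The second partner" is reagent.
- An order is taken over about fifteen percent of the charge, up and down.

Both start from the balance of the limiting reagent. In the red run that is starting material, charged at 0.100 M against 0.300 M of reagent, and what was charged is now target plus whatever else it has become. Late red and teal readings hold target near 30.7% of the charge.

For speed they use the mark time, when target reaches a quarter of the charge, interpolated between readings: 59.8 s in red, 50.2 s in amber and 28.4 s in teal. The red run gives 17.9 M·s for the mark time multiplied by charged [reagent], the reagent-time.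

Ines sees a pseudo-first-order lag, its time constant inverse in [reagent] and blind to the charge of starting material, so the reagent-time should hold from run to run. Teal gives 17.1 M·s, which suits her, and from red she expects amber's mark at 69.0 s.

Marek answers that amber reached it earlier, while one reading's scatter moves that mark by about 3.20 s. Amber's reagent-time is 13.1 M·s. If the rate goes as a power of [starting material], the reagent-time goes as the charge to one minus that power, so the power reads 0.376, below first order. He suspects that starting material pairs with itself.

My reckoning follows Marek: order in [starting material] about 0.376, and from teal against red, order in [reagent] about 1.07. The green run has red's charge of starting material, so its mark falls near 9.45 s, far before 110 s, and I expect it flat at about 30.7%.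

The forecast sides with Ines, with orders 1 and 1, 31% and "nothing beyond the main steps", holding that the “final yield therefore scales with starting material”.

The flask gives orders 0.57 and 1.0, 31.8% and "the substrate pairs with itself".

    starting material + reagent → target (0.1710 /M/s)
    starting material + reagent → side product (0.3660 /M/s)
    2 starting material ⇌ idle substrate dimer, settled at all times (238.0 /M)

The amber run proves Marek right: its reagent-time is 13.7 M·s against 18.1 M·s in the red run. The joining of starting material into idle substrate dimer holds the order at 0.57; without that joining it stands at 1.1. Ines keeps the order in reagent, which the pairing does not set, and the share of target in the green run, which the pairing does not change: with red's reagent-time of 17.9 M·s, green's mark is reckoned near 9.45 s, and at 110 s target in the green run stands at 31.8% of the starting material charged.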